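## Retrosynthetic overview

1. Locants follow 1-benzoxepine numbering (O1, C2, C3, C4, C5, C5a, C6–C9, C9a; the exocyclic carbon on C2 is C1'). The oxirane comes last, by epoxidation of C3=C4 of diene 12. The (E)-bromomethylidene comes from gem-dibromide 11 by removal of the bromine cis to O1, and C1' from methylenation of the lactone carbonyl C2 of 8.
2. The oxepane ring (O1, C2, C3, C4, C5, C5a, C9a) is not closed but grown: the six-membered lactone ring of 4 takes in one carbon (the future C3) between C2 and its α-carbon. This is done by dibromocarbene addition to the ketene silyl acetal and opening of the cyclopropane (4 → 7); the bromine left on C3 is then exchanged for methyl.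
3. Enabling feature: in the oxepane, C2 is at the carboxyl oxidation level (hidden as an enol ether), is bonded to O1, and has as neighbour C3, which carries only a methyl and a π or epoxide bond to C4. O1–C2(=O)–C3(Me)=C4 is therefore what a carbene carbon pushed into the O1–C2(OSi)=C unit of a δ-lactone gives, and the two oxygens on C2 drive the ring opening.
4. Cyclohexane ring A and the lactone ring, with C5a, C7 and C9a, come together from tert-butyl ester 3 by one enantioselective bromonium-induced polyene cyclization; 3 comes from geranyl bromide and tert-butyl acetate.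
5. Order of ring formation: cyclohexane plus six-membered lactone (step 2), oxepane by one-carbon expansion (step 3), oxirane (step 8).

Key step: step 3

Assumption: the enantiomer of the chiral Lewis-base catalyst that gives the 6S bromide in step 2 has to be found by a test run, since the sense of induction cannot be predicted for an ester-terminated substrate (chromene locants are used for 4–6).

## Route

Step 1
Reactants: 1 geranyl bromide ((2E)-1-bromo-3,7-dimethylocta-2,6-diene); 2 tert-butyl acetate
Product: 3 tert-butyl (4E)-5,9-dimethyldeca-4,8-dienoate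
Conditions: 2, LDA, THF, −78 °C; then 1, DMPU, −78 → 0 °C
Reagents that add atoms: none
Why: Alkylation of a lithium ester enolate at a primary allylic bromide (SN2) is a standard C–C bond formation that keeps the E alkene and forms no stereocentre.

Step 2
Reactants: 3 tert-butyl (4E)-5,9-dimethyldeca-4,8-dienoate
Product: 4 (4aS,6S,8aS)-6-bromo-5,5,8a-trimethyloctahydro-2H-chromen-2-one
Conditions: chiral 3,3'-diaryl-BINOL thiophosphoramide (Lewis base catalyst, 10 mol %), DBDMH (0.6 equiv), toluene/CH2Cl2, −78 °C
Reagents that add atoms: 1,3-dibromo-5,5-dimethylhydantoin (DBDMH), CC1(C)N(Br)C(=O)N(Br)C1=O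
Why: In this catalytic enantioselective bromonium-induced polyene cyclization the chiral Lewis base should deliver Br+ to one face of the terminal C8=C9 alkene (sets C6), the E-configured C4=C5 alkene should add through a chair-chair transition state with anti addition (sets C4a and C8a trans, bromine equatorial), and the ester carbonyl oxygen should capture the tertiary cation with loss of 2-methylpropene to close the six-membered lactone.

Step 3
Reactants: 4 (4aS,6S,8aS)-6-bromo-5,5,8a-trimethyloctahydro-2H-chromen-2-one
Product: 7 (5aS,7S,9aS)-3,7-dibromo-6,6,9a-trimethyl-5,5a,6,7,8,9-hexahydro-1-benzoxepin-2(9aH)-one, via ketene silyl acetal 5 (not isolated), via dibromocyclopropane 6 (not isolated)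
Conditions: LDA, THF, −78 °C; TBSCl, DMPU, −78 → 0 °C; solvent change to pentane; CHBr3, KOtBu, −30 °C → rt
Reagents that add atoms: bromoform, BrC(Br)Br (its carbon becomes C3 and one bromine stays on it); tert-butyldimethylsilyl chloride, CC(C)(C)[Si](C)(C)Cl (silyl group present only in 5 and 6)
Why: O-silylation of the lactone enolate turns the six-membered lactone ring (O1, C2, C3, C4, C4a, C8a) into a cyclic ketene silyl acetal, whose electron-rich C2=C3 bond takes up dibromocarbene in a concerted [2+1] addition to give the 2-oxabicyclo[4.1.0]heptane 6. Ionisation of the bromide that lies over the six-membered ring, with disrotatory electrocyclic opening of the shared C2–C3 bond (cyclopropyl-to-allyl cation, pushed by the two oxygens on C2 and paid for by the release of cyclopropane strain), puts the carbene carbon between C2 and the old C3, and loss of the silyl group to bromide leaves the 3-bromo-oxepin-2-one 7. The closest known reaction type is the dihalocarbene ring expansion of cyclic silyl enol ethers and ketene silyl acetals to 2-halo-enones and 2-halo-acrylates one carbon larger. The only ring that is closed is the cyclopropane (cheletropic carbene addition to the alkene); the seven-membered ring is not closed but arises when the internal bond of that cyclopropane breaks, and its new C3=C4 bond can only be cis. No stereocentre is formed, and C5a, C7 and C9a of 7 (C4a, C6 and C8a of 4) lie away from the reacting atoms and are kept. The step needs O- and not C-silylation (TBSCl with DMPU), carbene addition to the one alkene present and survival of the secondary bromide, which is equatorial, has no antiperiplanar hydrogen and should not eliminate with KOtBu at low temperature.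

Step 4
Reactants: 7 (5aS,7S,9aS)-3,7-dibromo-6,6,9a-trimethyl-5,5a,6,7,8,9-hexahydro-1-benzoxepin-2(9aH)-one
Product: 8 (5aS,7S,9aS)-7-bromo-3,6,6,9a-tetramethyl-5,5a,6,7,8,9-hexahydro-1-benzoxepin-2(9aH)-one
Conditions: MeZnCl, Pd(PPh3)4 (5 mol %), THF, 40 °C
Reagents that add atoms: methylzinc chloride, C[Zn]Cl
Why: In this Negishi cross-coupling zerovalent palladium should insert only into the activated vinylic C3–Br bond of the 2-bromoacrylate unit, because the unactivated secondary alkyl bromide and the lactone are inert to Pd(PPh3)4 and MeZnCl; no stereocentre is formed.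

Step 5
Reactants: 8 (5aS,7S,9aS)-7-bromo-3,6,6,9a-tetramethyl-5,5a,6,7,8,9-hexahydro-1-benzoxepin-2(9aH)-one
Product: 9 (5aS,7S,9aS)-7-bromo-3,6,6,9a-tetramethyl-2-methylidene-2,5,5a,6,7,8,9,9a-octahydro-1-benzoxepine
Conditions: Cp2TiMe2 (3 equiv), toluene, 70 °C, dark; basic alumina work-up
Reagents that add atoms: dimethyltitanocene (Petasis reagent), C[Ti](C)(C1C=CC=C1)C1C=CC=C1
Why: Petasis methylenation of the ester carbonyl (Cp2Ti=CH2 formed on heating adds [2+2] to C2=O and cycloreverts) should convert the conjugated lactone regiospecifically into the 2-alkoxy-1,3-diene under neutral conditions that spare the acid-labile enol ether; no stereocentre is formed.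

Step 6
Reactants: 9 (5aS,7S,9aS)-7-bromo-3,6,6,9a-tetramethyl-2-methylidene-2,5,5a,6,7,8,9,9a-octahydro-1-benzoxepine
Product: 11 (5aS,7S,9aS)-7-bromo-2-(dibromomethylidene)-3,6,6,9a-tetramethyl-2,5,5a,6,7,8,9,9a-octahydro-1-benzoxepine, via monobromide 10 (not isolated)
Conditions: NBS (2.2 equiv), 2,6-lutidine, CH2Cl2, −78 → 0 °C
Reagents that add atoms: N-bromosuccinimide, O=C1CCC(=O)N1Br
Why: This is a twofold electrophilic vinylic bromination by addition–elimination, in which Br+ adds to the terminal enol-ether carbon C1' to give an O1-stabilised oxocarbenium ion, the base removes the acidified C1' proton, and the sequence repeats on 10, so that the E/Z mixture at the monobromide stage is of no consequence; no stereocentre is formed.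

Step 7
Reactants: 11 (5aS,7S,9aS)-7-bromo-2-(dibromomethylidene)-3,6,6,9a-tetramethyl-2,5,5a,6,7,8,9,9a-octahydro-1-benzoxepine
Product: 12 (2E,5aS,7S,9aS)-7-bromo-2-(bromomethylidene)-3,6,6,9a-tetramethyl-2,5,5a,6,7,8,9,9a-octahydro-1-benzoxepine
Conditions: Bu3SnH (1.05 equiv), Pd(PPh3)4 (4 mol %), toluene, rt
Reagents that add atoms: none
Why: In this palladium-catalysed hydrogenolysis of a 1,1-dibromoalkene, oxidative addition should take place at the less hindered C–Br bond, the one cis to O1 and away from the C3 methyl that lies in the diene plane next to the other bromine, and Sn–H transmetalation with reductive elimination under retention leaves the bromine cis to C3, which is the E geometry.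

Step 8
Reactants: 12 (2E,5aS,7S,9aS)-7-bromo-2-(bromomethylidene)-3,6,6,9a-tetramethyl-2,5,5a,6,7,8,9,9a-octahydro-1-benzoxepine
Product: 13 (2E,3R,4R,5aS,7S,9aS)-7-bromo-2-(bromomethylidene)-3,4-epoxy-3,6,6,9a-tetramethyldecahydro-1-benzoxepine (CNP0375295.1)
Conditions: mCPBA (1.0 equiv), NaHCO3, CH2Cl2, −20 °C
Reagents that add atoms: 3-chloroperoxybenzoic acid (mCPBA), OOC(=O)c1cccc(Cl)c1
Why: In this Prilezhaev epoxidation the trisubstituted C3=C4 bond should be more nucleophilic than the bromine-deactivated enol-ether bond C2=C1', and the peracid should approach from the face opposite the axial C9a methyl (the face of H-5a), which sets C3 and C4 as 3R,4R.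

## Compound list

1 | geranyl bromide, (2E)-1-bromo-3,7-dimethylocta-2,6-diene | CC(C)=CCC/C(C)=C/CBr | starting material
2 | tert-butyl acetate | CC(=O)OC(C)(C)C | starting material
3 | tert-butyl (4E)-5,9-dimethyldeca-4,8-dienoate | CC(C)=CCC/C(C)=C/CCC(=O)OC(C)(C)C | intermediate
4 | (4aS,6S,8aS)-6-bromo-5,5,8a-trimethyloctahydro-2H-chromen-2-one (trans-fused, bromine equatorial) | CC1(C)[C@@H](Br)CC[C@]2(C)OC(=O)CC[C@@H]12 | intermediate
5 | ketene silyl acetal, tert-butyl{[(4aS,6S,8aS)-6-bromo-5,5,8a-trimethyl-4a,5,6,7,8,8a-hexahydro-4H-chromen-2-yl]oxy}dimethylsilane | CC1(C)[C@@H](Br)CC[C@]2(C)OC(O[Si](C)(C)C(C)(C)C)=CC[C@@H]12 | intermediate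
6 | dibromocyclopropane adduct of 5: 7,7-dibromo-1-(tert-butyldimethylsilyloxy)-2-oxabicyclo[4.1.0]heptane unit fused to the bromocyclohexane, cyclopropane cis-fused and drawn on the face opposite the C8a methyl (either face leads to 7) | CC1(C)[C@@H](Br)CC[C@]2(C)O[C@]3(O[Si](C)(C)C(C)(C)C)C(Br)(Br)[C@@H]3C[C@@H]12 | intermediate
7 | (5aS,7S,9aS)-3,7-dibromo-6,6,9a-trimethyl-5,5a,6,7,8,9-hexahydro-1-benzoxepin-2(9aH)-one | CC1(C)[C@@H](Br)CC[C@]2(C)OC(=O)C(Br)=CC[C@@H]12 | intermediate
8 | (5aS,7S,9aS)-7-bromo-3,6,6,9a-tetramethyl-5,5a,6,7,8,9-hexahydro-1-benzoxepin-2(9aH)-one | CC1(C)[C@@H](Br)CC[C@]2(C)OC(=O)C(C)=CC[C@@H]12 | intermediate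
9 | (5aS,7S,9aS)-7-bromo-3,6,6,9a-tetramethyl-2-methylidene-2,5,5a,6,7,8,9,9a-octahydro-1-benzoxepine | CC1(C)[C@@H](Br)CC[C@]2(C)OC(=C)C(C)=CC[C@@H]12 | intermediate
10 | (5aS,7S,9aS)-7-bromo-2-(bromomethylidene)-3,6,6,9a-tetramethyl-2,5,5a,6,7,8,9,9a-octahydro-1-benzoxepine, drawn as the expected main Z isomer (geometry of no consequence) | CC1(C)[C@@H](Br)CC[C@]2(C)O/C(=C\Br)C(C)=CC[C@@H]12 | intermediate
11 | (5aS,7S,9aS)-7-bromo-2-(dibromomethylidene)-3,6,6,9a-tetramethyl-2,5,5a,6,7,8,9,9a-octahydro-1-benzoxepine | CC1(C)[C@@H](Br)CC[C@]2(C)OC(=C(Br)Br)C(C)=CC[C@@H]12 | intermediate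
12 | (2E,5aS,7S,9aS)-7-bromo-2-(bromomethylidene)-3,6,6,9a-tetramethyl-2,5,5a,6,7,8,9,9a-octahydro-1-benzoxepine | CC1(C)[C@@H](Br)CC[C@]2(C)O/C(=C/Br)C(C)=CC[C@@H]12 | intermediate
13 | (2E,3R,4R,5aS,7S,9aS)-7-bromo-2-(bromomethylidene)-3,4-epoxy-3,6,6,9a-tetramethyldecahydro-1-benzoxepine (CNP0375295.1) | CC1(C)[C@@H](Br)CC[C@]2(C)O/C(=C/Br)[C@]3(C)O[C@@H]3C[C@@H]12 | target

## Step count and risks

Total step count: 8. Longest linear sequence: 8 steps (1 → 13).

Steps most likely to fail:

1. Step 2. What may go wrong: bromonium formation at the internal C4=C5 alkene followed by capture by the ester carbonyl (direct bromolactonization), or weak enantiofacial control with an ester as terminating group. Fallback: setting out from 3, the cyclization is run without asymmetric induction using the stoichiometric bromonium source BDSB (Et2SBr·SbCl5Br, MeNO2, −25 °C). This should give the trans-fused lactone as a racemate, that is 4 together with (4aR,6R,8aR)-6-bromo-5,5,8a-trimethyloctahydro-2H-chromen-2-one F1. The enantiomers are separated by preparative chromatography on a chiral stationary phase, and the route is rejoined at 4.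

2. Step 8. What may go wrong: poor chemoselectivity, that is oxidation of the bromo enol ether bond C2=C1' in competition with C3=C4, with loss of the acid-labile product, or poor facial selectivity. Fallback: setting out from 11, the epoxidation is moved to the gem-dibromide stage, where two bromines deactivate the enol ether. mCPBA with NaHCO3 in CH2Cl2 should give (3R,4R,5aS,7S,9aS)-7-bromo-2-(dibromomethylidene)-3,4-epoxy-3,6,6,9a-tetramethyldecahydro-1-benzoxepine F2. The hydrogenolysis with Pd(PPh3)4 and Bu3SnH is then carried out on F2 and should remove the bromine cis to O1, coming back to the route at 13.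

3. Step 6. What may go wrong: deprotonation of the bromo-oxocarbenium intermediate at C5 instead of C1' (migration of the diene into the ring), or an incomplete second bromination. Fallback: setting out from 8, the gem-dibromide is made by carbonyl olefination instead of C–H bromination. Ramirez dibromomethylenation of the lactone carbonyl (CBr4, PPh3, toluene, reflux), a reaction known on lactones, should give 11 directly without passing through 9 and 10. The route is rejoined at 11, and this fallback makes no new compound (F0).

Further compounds

F1 | step 2 | (4aR,6R,8aR)-6-bromo-5,5,8a-trimethyloctahydro-2H-chromen-2-one (enantiomer of 4) | CC1(C)[C@H](Br)CC[C@@]2(C)OC(=O)CC[C@H]12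
F2 | step 8 | (3R,4R,5aS,7S,9aS)-7-bromo-2-(dibromomethylidene)-3,4-epoxy-3,6,6,9a-tetramethyldecahydro-1-benzoxepine | CC1(C)[C@@H](Br)CC[C@]2(C)OC(=C(Br)Br)[C@]3(C)O[C@@H]3C[C@@H]12
F0 | step 6 | none | none
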